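The ratio of target made to reagent charged, read at 1.50 h, is 20.9% in the north-west run and 22.1% in the south-east run, although the south-east run holds 3.96 times the substrate. I therefore take the making of target as zero order in substrate at these early readings, with reagent passing from the second phase into the first, where the substrate sits, and target partly crystallising.

| flask | substrate | reagent in the second phase | remark | time | volume of the second phase over the first |
|---|---|---|---|---|---|
| north-west | 0.048 M | 0.105 M | run made earlier |  |  |
| south-east | 0.19 M | 0.105 M | run made earlier |  |  |
| north-east | 0.095 M | 0.16 M | run made earlier |  |  |
| flask | 0.095 M | 0.105 M |  | 5.0 h | 2.0 |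

| run | time / h | target / % | crystals / % |
|---|---|---|---|
| north-west | 1.50 | 45.7 | 12.1 |
| north-west | 3.00 | 73.9 | 45.1 |
| north-west | 5.00 | 86.1 | 64.1 |
| north-west | 6.00 | 83.2 | 64.8 |
| south-east | 1.50 | 12.2 | 5.3 |
| south-east | 3.00 | 20.5 | 15.2 |
| south-east | 5.00 | 31.8 | 24.0 |
| south-east | 6.00 | 35.5 | 29.5 |
| north-east | 0.500 | 12.6 | 0 |
| north-east | 1.00 | 25.6 | 7.3 |
| north-east | 2.50 | 56.4 | 36.6 |
| north-east | 6.00 | 90.4 | 78.3 |

(scatter of a reading: 1 percentage point)

- for target the crystals are counted in
- in the second phase: reagent in the second phase; everything else is in the first
- charges count per volume of the first phase; a concentration in a rate is the amount of a species over the volume of its own phase; every rate counts per litre of the first phase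
- as a solid, counted per litre of solution: crystals
- the earlier runs hold the two phases in the same ratio of volumes as the flask asked about

1. amount of target and crystals together at 5.0 h, in percent of the substrate charged
2. concentration of target in solution at 5.0 h, in percent of saturation

The target column counts the crystals in, so I can follow the reagent directly, taking one reagent per target. A species that loses a fixed fraction λ per hour has a half-life equal to the natural logarithm of 2 over λ. The last south-east reading, with 64.5% of the substrate still unconverted, gives λ = 0.171 h⁻¹, and hence the reagent half-life, the time in which the second phase loses half its reagent while ample substrate remains, of 4.04 h. The north-east run, with another reagent charge, gives 0.163 h⁻¹ at 2.50 h.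

The flask runs for 1.24 half-lives, so I expect 42.4% of the reagent left and target at 63.6% of the substrate, with 36.4% of the substrate unconverted.

The forecast gives 65% (58% to 72%) for y, 1.4 percentage points above my figure, and 165% (125% to 220%) for sat, on the ground “about first order in reagent and nearly zero order in substrate until substrate runs low”.

The flask gives 61.5% and 136%, which leaves the forecast's sat 29 points high.

    reagent in the reaction phase ⇌ reagent in the second phase, rate k1*([reagent in the reaction phase] - [reagent in the second phase]/K1) per volume of the first phase (partition coefficient = 1.60, kL = 0.590 h⁻¹)
    substrate + reagent in the reaction phase → target (k = 320 M⁻¹ h⁻¹)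
    reagent in the reaction phase + target → over-reacted product (k = 35.0 M⁻¹ h⁻¹)
    2 reagent in the reaction phase → homo dimer (k = 0.940 M⁻¹ h⁻¹)
    crystals ⇌ target, rate k5*(cs5 - [target]) while solid is left; crystals form when [target] > cs5 (solubility = 10.0 mM, k = 2.10 h⁻¹)

At 1.94 h the flask's reagent in the reaction phase has a half-life of 2.0 min by the step to target, far shorter than my 4.04 h for the reagent in the second phase, and it is made 1.00 times as fast as it is used up. At 5.0 h the flask holds 40.9% of its reagent charge in the second phase against my 42.4%, and the neighbour with 0.24 M of substrate, reckoned with the same half-life, reaches 25.2% of target against its simulated 25.8%.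

The earlier runs and the new flask were computed with made-up constants, and the scatter is random.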